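The data were computed on assumed constants, noise included.

A percent of X per day is the unit in which to read these flasks.

| flask | X | G | Z | remark | time |
|---|---|---|---|---|---|
| elm | 0.020 M | 0.024 M | 0.030 M | run made earlier |  |
| maple | 0.020 M | 0.024 M | 0.042 M | run made earlier |  |
| ash | 0.020 M | 0.024 M | 0.066 M | run made earlier |  |
| winter | 0.020 M | 0.0240 M | 0.0300 M (fed, over 3.20 d) | all but Z at the start; Z goes in evenly over 3.20 d, the run ends at 4.0 d | 4.0 d |
| autumn | 0.020 M | 0.0240 M | 0.0300 M | one stirred flow tank at steady state, fed with the mixture as stated, mean residence time 4.0 d |  |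
| spring | 0.020 M | 0.0240 M | 0.0300 M | everything together in a closed stirred flask, run for 4.0 d | 4.0 d |
| midnight | 0.020 M | 0.0240 M | 0.0300 M | a single well-mixed tank run continuously and read at steady state, 40.0 d in it on average |  |

| run | time / d | Q / % | L / % | X / % |
|---|---|---|---|---|
| elm | 0.333 | 39 | 4 | 62 |
| elm | 1.04 | 54 | 4 | 40 |
| elm | 1.67 | 56 | 12 | 32 |
| elm | 3.00 | 50 | 25 | 23 |
| elm | 4.00 | 44 | 30 | 21 |
| maple | 0.208 | 34 | 0 | 67 |
| maple | 0.333 | 48 | 2 | 49 |
| maple | 0.625 | 63 | 7 | 37 |
| maple | 1.25 | 65 | 12 | 24 |
| maple | 2.50 | 61 | 27 | 11 |
| ash | 0.208 | 51 | 0 | 52 |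
| ash | 0.333 | 63 | 3 | 39 |
| ash | 0.625 | 78 | 6 | 15 |
| ash | 1.25 | 77 | 24 | 4 |
| ash | 2.50 | 63 | 43 | 4 |

(scatter of a reading: 2 percentage points)

1. the set-up with the highest amount of Q at the outlet or at the end, in percent of the X put in ("none" if the first two lie within 2 percentage points) (winter / autumn / spring / midnight / none)
2. amount of Q at the outlet or at the end, in percent of the X put in, winter
3. amount of Q at the outlet or at the end, in percent of the X put in, autumn
4. amount of Q at the outlet or at the end, in percent of the X put in, spring
5. amount of Q at the outlet or at the end, in percent of the X put in, midnight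

- L is meant together with its E
- the stated concentrations are those of everything mixed, before any reaction; amounts are the same in each set-up
- the numbers in the tables scatter with a standard deviation of 2 percentage points
- steps thought possible: X + Z -> Q; G + L <-> E; Z + G -> D; Q + D -> L
- the feed brings no volume worth counting
- the earlier runs were made in a closed, stirred flask

How long does a Q last in elm? Between 1.67 d and 4.00 d, L gains 18 percentage points in 2.33 d, while Q averages 50.0%. Each L costs one Q, so the mean Q divided by that gain gives the Q-life, 6.47 d: a pseudo-first-order life, read from scattered readings.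

Why not take it from the fall of Q? Over that stretch X drops from 32% to 21%, so Q is still being fed.

What is the life good for? L at the end is roughly the Q-days, the area under the Q curve, divided by the Q-life.

And spring? It has elm's charge in a closed flask, so I read elm: Q 44% at 4.00 d.

And winter? My reckoning lets Q climb evenly to elm's peak reading, 56%, over the 3.20 d of dosing and then hold it until 4.0 d. That makes 1.34 d of Q-days and so L of 20.8%, less than elm's 30%. With X left as in elm, the remainder is Q: 58.2%.

Isn't that X borrowed? Yes, and dosed Z may leave more X. My reckoned lead over elm's reading for spring is 14 points, and each point of extra X left comes off it. The life is borrowed too, since D in winter need not match elm.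

And autumn? Q stays 4.0 d on average, so L over Q should be the stay over the life, 0.618.

The forecast gives 55% for winter (49% to 61%), 40% for autumn, 45% for spring and 21% for midnight, and picks winter, since “dosing keeps Q and D low for longer”.

The flask answers winter, with these steps behind it:

    X + Z → Q (k = 2.60 M⁻¹ h⁻¹)
    G + L ⇌ E, settled at all times (K = 39.9 M⁻¹)
    Z + G → D (k = 1.71 M⁻¹ h⁻¹)
    Q + D → L (k = 0.713 M⁻¹ h⁻¹)

Winter ends at 53.4% of Q, the highest of the set, with 31.0% of X and 15.6% of L; spring ends at 44.8% of Q and midnight holds 21.5%. The same even climb, now to 53.4%, comes to 1.28 d of Q-days, and through the Q-life of 6.47 d these give L of 19.8%, more than the 15.6% found, so on this reckoning winter's own life is 8.21 d, longer than elm's. In autumn the stay over the life gave 0.618, and the tank holds 40.5% of Q and 20.5% of L, a ratio of 0.506.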